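Of the first end groups you charge, part stands at the asked time as links (L) and part as isomer of the product (E). The feed changes how long that part has been links.

| flask | first end groups | second end groups | remark | time |
|---|---|---|---|---|
| theta | 0.091 M | 0.091 M | run made earlier |  |
| zeta | 0.13 M | 0.091 M | run made earlier |  |
| beta | 0.20 M | 0.091 M | run made earlier |  |
| epsilon | 0.091 M | 0.045 M | run made earlier |  |
| winter | 0.091 M | 0.0910 M | everything together at the start | 1.5 h |
| midnight | 0.091 M | 0.0910 M (fed, over 80 min) | all else is in the flask from the start; the feed brings no volume worth counting | 1.5 h |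
| dawn | 0.091 M (fed, over 80 min) | 0.0910 M | all else is in the flask from the start; the feed brings no volume worth counting | 1.5 h |

| run | time / min | isomer of the product / % | links / % |
|---|---|---|---|
| theta | 8.00 | 0.8 | 17.0 |
| theta | 15.0 | 3.6 | 26.5 |
| theta | 40.0 | 14.1 | 38.8 |
| theta | 90.0 | 35.5 | 35.6 |
| zeta | 12.0 | 1.6 | 22.5 |
| zeta | 30.0 | 9.0 | 32.3 |
| zeta | 60.0 | 20.9 | 33.7 |
| zeta | 90.0 | 31.3 | 29.6 |
| beta | 8.00 | 1.9 | 15.2 |
| beta | 15.0 | 3.0 | 22.4 |
| beta | 40.0 | 11.1 | 27.3 |
| beta | 90.0 | 24.2 | 19.8 |
| epsilon | 8.00 | 0.4 | 9.9 |
| epsilon | 15.0 | 2.3 | 13.4 |
| epsilon | 40.0 | 7.1 | 21.1 |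
| epsilon | 90.0 | 21.3 | 20.3 |

(each reading ± 0.5 percentage points)

- which flask leads in amount of isomer of the product, in percent of the first end groups charged ("all alike" within 1.5 percentage points) (winter / midnight / dawn / all alike)
- how much isomer of the product is there at the end, in percent of the first end groups charged: winter
- how much isomer of the product is there at the end, in percent of the first end groups charged: midnight
- how much isomer of the product is there at the end, in percent of the first end groups charged: dawn



Theta has winter's recipe, so I read the rule there: I take E as proportional to the area under L, and replace the L curve by its mean L̄. By trapezoids, L̄ over 90.0 min is 32.2%, so the isomerisation coefficient λ, E divided by the area under L, reads 0.0123 min⁻¹.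

The time scales climb in order. Coupling comes first: theta's conversion, taken as second order, gives τ = 36.6 min to couple half of equal charges. Raising first end groups 2.20-fold (beta) raises the amount coupled by 8.00 min 2.11-fold, and theta's 2.02-fold second end groups over epsilon give 1.73-fold, so I treat the two ends alike. Next comes the feed, 80 min, then the isomerisation time, the inverse of λ, 81.6 min, just short of the asked 90 min.

As a rough step of my own, I replace the feed by its mean too: one dose arriving 40.0 min late. In this estimate, midnight and dawn are theta's run cut to 50.0 min. Holding L at its 40.0 min reading past that point, λ gives 17.5% for each, against 35.5% for winter.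

The forecast, above my fed figure, gives 35.7% for winter and 19% and 19% for midnight and dawn: “Links form later, so they have less time to isomerise.”

The flask gives 36.2% in winter and 19.9% and 19.9% in midnight and dawn, so winter leads, and my fed figure fell 2.4 percentage points short. At 0.750 h midnight held 18.0% links and winter 39.3%, though both end at 35.6%. λ on midnight's simulated links gives 20.2%.

    links ⇌ isomer of the product (K = 3.90, k = 2.30 × 10⁻⁴ s⁻¹)
    first end groups + second end groups → links + by-product (k = 0.00520 M⁻¹ s⁻¹)

In the neighbour of winter with 0.055 M of second end groups, 24.8% links at 1.50 h, with theta's ratio of mean to end, make λ give 24.7%. The computed flask holds 24.5%.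

The runs come from a simulation for substances that don't exist; the scatter is artificial.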